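## The problem

Target **33** is a germacranolide. Locants used throughout: ring carbons C1–C10, lactone carbons C11–C13, C14 (methyl on C10), C15 (hydroxymethyl on C4); configuration 1R,4S,6R,7S,8R,10S, with a (2R)-2-methylbutanoate on O8.

- The ten-membered carbocycle is trans-fused across C6–C7 to an α-methylene-γ-butyrolactone (O–C6, C7, C11=C13, C12). Closing a ten-membered ring fights transannular strain and entropy, so the closing bond should carry as little stereochemical duty as possible.
- C6, C7 and C8 form a contiguous triad. C7 (from a building block) can control C6 within the five-membered lactone. C8 must be set against an adjacent, already substituted centre.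
- The C1–C10 epoxide is cis (C2 and C9 on the same side), so it comes from a Z-trisubstituted C1=C10 olefin. A free 8-hydroxyl, homoallylic to that olefin, can deliver the oxygen.
- C4 is isolated from the other centres and lies α to the C3 ketone, so it is epimerizable and difficult to relay.
- **Feature that enables the key step:** the oxygen-bearing C8 is homoallylic to the Z C1=C10 bond of the ten-membered ring through C9 (O–C8–C9–C10(CH3)=C1). This is the retron of a carbonyl allylation with allylic transposition. The C10 methyl group is the substituent that forces Z geometry in a closed transition state.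
- Sensitive groups: the C3 ketone is β to the C15 hydroxyl (retro-aldol, dehydration) and β,γ to the epoxide (base-induced E1cB opening). The α-methylene lactone is a Michael acceptor, the trisubstituted epoxide is acid-labile, and the ester α-centre can epimerize. The ketone and primary alcohol should therefore appear last, under neutral conditions.

## Retrosynthesis

**33 ⇒ 31 ⇒ 30 ⇒ 29.** The C3 ketone and C15 hydroxyl are not carried through the route. They are traced to spiro-epoxy ketone **31**, whose C4–O bond is cleaved reductively in the last step. This avoids any protecting group on C15 and any basic step once the β-hydroxy ketone exists. **31** comes from epoxy alcohol **30**, and **30** from allylic alcohol **29**. C3 and C4 of **29**–**31** both become trigonal (ketone, then enolate **32**), so their epimers converge. The forward sequence needs only chemoselective oxidations and a controlled protonation at C4.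

**29 ⇒ 27.** The ring is cut at C3–C4. This is the only ring bond whose formation creates no lasting stereocentre, and its termini (an aldehyde and a 2-bromoalkene) survive all earlier steps. Closure at C6–C7 or C7–C8 would instead have to set two centres inside a macrocyclic transition state. Precursor **27** is open-chain and already carries five of the six ring stereocentres. The forward reaction is a Nozaki–Hiyama–Kishi cyclization (via **28**).

**27 ⇒ 26 ⇒ 25 ⇒ 23 ⇒ 22 ⇒ 19.** Only functional-group changes: oxidation, PMB cleavage, esterification with **24**, epoxidation and lactone methylenation. The order matters. The free 8-hydroxyl of **22** directs the epoxidation before it is acylated, and the strongly basic methylenation comes before any epoxide or ketone exists.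

**19 ⇒ 10 + 17 (key cut).** The C8–C9 bond is cut and the olefin is moved from C1=C10 back to C9=C10, with boron on C1. This removes the Z-trisubstituted olefin, the C8 stereocentre and the fragment union in one operation. The neighbouring cuts (C9–C10 or C1–C2) would need a preformed Z-alkenyl metal and would leave C8 to substrate control. Aldehyde **10** has 8 carbons and boronate **17** has 6 skeletal carbons, against 14 skeletal carbons and three contiguous centres in **19**. The forward reaction must transfer chirality from C1 to C8 and override the bias of C7.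

**17 ⇒ 13 + 14; 13 ⇒ 11 + 12.** The C1–C10 bond is cut. The α-chiral allylboronate **17** comes from lithiation–borylation of carbamate **13** (via **15**, **16**) with commercial isopropenylboronate **14**. Sparteine sets the C1 configuration.

**10 ⇒ 7 ⇒ 5 + 6; 5 ⇒ 3 ⇒ 1 + 2.** The trans-lactone aldehyde **10** is traced through a retro-aldol/lactonization cascade (via **8**, **9**) to cyclopropane **7**. **7** comes from Hosomi–Sakurai addition of silane **6** to aldehyde **5**. **5** comes from ozonolysis (via **4**) of the furoate cyclopropane **3**, made from **1** and **2**. The cyclopropane stores C7, and **6** brings C4, C5, C15 and the alkenyl bromide for ring closure.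

## Roads not taken

**Alternative 1:** Cut C6–C7 and the lactone C–O bond (the most obvious route). The forward key step is an intramolecular chromium- or indium-mediated allylation of seco-aldehyde **A1**, a 2-(bromomethyl)enoate, closing ring and lactone together. The chosen plan is better for three reasons. In **A1** the macrocyclic transition state must set C6 and C7 relative to C8 with no reliable model, and a chair with the Z-bromide predicts the syn adduct, i.e. the cis-lactone. The Z C1=C10 olefin still has to be built separately. **A1** needs four differentiated oxygen functions and a long linear sequence before the key step.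

**Alternative 2:** Cut C1=C10. The forward key step is ring-closing metathesis of diene **A2** with second-generation Grubbs catalyst. A trisubstituted olefin inside a ten-membered ring is strained, so dimerization competes. The geometry would be left to the catalyst and the ring, the 1,1-disubstituted olefin initiates poorly, and the α-methylene lactone competes for the carbene. The chosen plan fixes the geometry in an open-chain, closed transition state.

**Alternative 3:** Cut C5–C6 and add a C3–C8 bond: anionic oxy-Cope ring expansion of divinylcyclohexenol **A3** to cyclodecadienone **A4**. This gives the Z olefin (inherited from the six-membered ring) and the C3 ketone at once. However, the enolate formed carries a β-alkoxy group at C15 and can eliminate, and C4 is set by uncontrolled protonation. The C6–C8 triad and the lactone would then have to be built on the mobile ring of **A4** from its E C7=C8 olefin, in at least five steps without dependable facial control.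

Key step: step 7

Assumption: compounds **29**–**31** are carried as epimer mixtures at C3 and/or C4, because both centres become trigonal before the target is reached.

## Route

Step 1
Reactants: 1 methyl furan-2-carboxylate; 2 ethyl diazoacetate
Product: 3 6-ethyl 3-methyl (1R,5R,6R)-2-oxabicyclo[3.1.0]hex-3-ene-3,6-dicarboxylate
Conditions: Cu(OTf)2 (cat.), 2,2'-isopropylidenebis[(4R)-4-isopropyl-2-oxazoline] (cat.), PhNHNH2 (cat.), CH2Cl2, 0 °C, slow addition of 2
Reagents that add atoms: none
Why: Copper-catalysed asymmetric cyclopropanation of the unsubstituted C4=C5 bond of the furan, with the ester exo; the bis(oxazoline) enantiomer is chosen to give the 1R,5R,6R series (the antipodal ligand gives the mirror image), and C5 of 3 becomes C7 of the target.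

Step 2
Reactants: 3 6-ethyl 3-methyl (1R,5R,6R)-2-oxabicyclo[3.1.0]hex-3-ene-3,6-dicarboxylate
Product: 5 ethyl (1R,2R,3R)-2-formyl-3-[(2-methoxy-2-oxoacetyl)oxy]cyclopropane-1-carboxylate, via ozonide 4 (not isolated)
Conditions: O3, CH2Cl2, −78 °C; then Me2S, −78 °C to rt
Reagents that add atoms: ozone, [O-][O+]=O
Why: Ozonolysis of the remaining enol-ether double bond gives the formylcyclopropane and turns the ring oxygen into an oxalate ester; no stereocentre is touched.

Step 3
Reactants: 5 ethyl (1R,2R,3R)-2-formyl-3-[(2-methoxy-2-oxoacetyl)oxy]cyclopropane-1-carboxylate; 6 (2-bromoprop-2-en-1-yl)trimethylsilane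
Product: 7 ethyl (1R,2S,3R)-2-[(1R)-3-bromo-1-hydroxybut-3-en-1-yl]-3-[(2-methoxy-2-oxoacetyl)oxy]cyclopropane-1-carboxylate
Conditions: BF3·OEt2, CH2Cl2, −78 to −40 °C; aq. NaHCO3
Reagents that add atoms: none
Why: Hosomi–Sakurai allylation; Felkin–Anh attack on the bisected cyclopropyl aldehyde sets C6 (R), and the reagent brings C5, C4, C15 and the alkenyl bromide needed for ring closure.

Step 4
Reactants: 7 ethyl (1R,2S,3R)-2-[(1R)-3-bromo-1-hydroxybut-3-en-1-yl]-3-[(2-methoxy-2-oxoacetyl)oxy]cyclopropane-1-carboxylate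
Product: 10 (2R,3S)-2-(2-bromoprop-2-en-1-yl)-5-oxooxolane-3-carbaldehyde, via cyclopropanol 8 (not isolated), via hydroxy ester aldehyde 9 (not isolated)
Conditions: Ba(OH)2·8H2O (0.5 equiv), MeOH, 0 °C
Reagents that add atoms: none
Why: Methanolysis of the oxalate frees a donor–acceptor cyclopropanol that opens by retro-aldol (C8 aldehyde, C11 methylene), and the C6 hydroxyl lactonizes onto the ethyl ester. The trans C6/C7 relation follows from the existing centres and is also the thermodynamic one at the epimerizable C7.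

Step 5
Reactants: 11 3-[(4-methoxyphenyl)methoxy]propan-1-ol; 12 N,N-di(propan-2-yl)carbamoyl chloride
Product: 13 3-[(4-methoxyphenyl)methoxy]propyl N,N-di(propan-2-yl)carbamate
Conditions: Et3N, CH2Cl2, reflux
Reagents that add atoms: none
Why: Standard carbamoylation of a primary alcohol; the carbamate is the directing and leaving group for the next step.

Step 6
Reactants: 13 3-[(4-methoxyphenyl)methoxy]propyl N,N-di(propan-2-yl)carbamate; 14 4,4,5,5-tetramethyl-2-(prop-1-en-2-yl)-1,3,2-dioxaborolane
Product: 17 2-[(3R)-5-[(4-methoxyphenyl)methoxy]-2-methylpent-1-en-3-yl]-4,4,5,5-tetramethyl-1,3,2-dioxaborolane, via lithiated carbamate 15 (not isolated), via boronate complex 16 (not isolated)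
Conditions: s-BuLi, (−)-sparteine, Et2O, −78 °C; then 14; then MgBr2·OEt2, −78 to 35 °C
Reagents that add atoms: none
Why: Sparteine-mediated carbamate lithiation removes the pro-S hydrogen, borylation occurs with retention, and the 1,2-metallate rearrangement moves the isopropenyl group to carbon with inversion (lithiation–borylation). This forms C1–C10 and should give the (R)-allylboronate.

Step 7
Reactants: 10 (2R,3S)-2-(2-bromoprop-2-en-1-yl)-5-oxooxolane-3-carbaldehyde; 17 2-[(3R)-5-[(4-methoxyphenyl)methoxy]-2-methylpent-1-en-3-yl]-4,4,5,5-tetramethyl-1,3,2-dioxaborolane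
Product: 19 (4R,5R)-5-(2-bromoprop-2-en-1-yl)-4-[(1R,3Z)-1-hydroxy-6-[(4-methoxyphenyl)methoxy]-3-methylhex-3-en-1-yl]oxolan-2-one, via borate ester 18 (not isolated)
Conditions: CH2Cl2, 0 °C to rt; then N(CH2CH2OH)3
Reagents that add atoms: none
Why: Boron binds the aldehyde oxygen and C9 adds to C8 through a closed six-membered chair (Zimmerman–Traxler) transition state while the C1–B bond breaks and the double bond moves to C1=C10. The closest known reaction type is the allylboration of aldehydes with α-substituted allylic pinacol boronates made by lithiation–borylation. No ring is closed; the step joins the two halves through C8–C9. The olefin geometry is set by the C10 methyl group: an equatorial C2 chain on C1 would eclipse it (A(1,2) strain), so the chain sits axial and ends cis to C9, which is Z. The C8 configuration is set by 1,3-chirality transfer from C1: with the aldehyde substituent (C7) equatorial, the chair from the (R)-boronate should give the (8R) carbinol. The selectivity needed is reagent control over the Felkin–Anh bias of C7, which is expected to oppose it. It should hold because the other aldehyde face is reachable only through the chair with an equatorial C2 chain, which is strongly disfavoured. The aldehyde reacts in preference to the lactone, and the alkenyl bromide and PMB ether are inert.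

Step 8
Reactants: 19 (4R,5R)-5-(2-bromoprop-2-en-1-yl)-4-[(1R,3Z)-1-hydroxy-6-[(4-methoxyphenyl)methoxy]-3-methylhex-3-en-1-yl]oxolan-2-one
Product: 22 (4R,5R)-5-(2-bromoprop-2-en-1-yl)-4-[(1R,3Z)-1-hydroxy-6-[(4-methoxyphenyl)methoxy]-3-methylhex-3-en-1-yl]-3-methylideneoxolan-2-one, via Mannich base 20 (not isolated), via methiodide 21 (not isolated)
Conditions: LDA (2.3 equiv), THF, −78 °C; CH2=NMe2+ I−; then MeI, MeOH; then aq. NaHCO3, CH2Cl2
Reagents that add atoms: Eschenmoser's salt (N,N-dimethylmethyleneiminium iodide), C=[N+](C)C.[I-]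
Why: Mannich reaction of the lactone enolate (as the alkoxide–enolate dianion) with Eschenmoser's salt, then quaternization and elimination, installs C13; C11 becomes trigonal, and −78 °C spares the alkenyl bromide. The trans-6,12-lactone is the thermodynamic one should the C8 alkoxide translactonize.

Step 9
Reactants: 22 (4R,5R)-5-(2-bromoprop-2-en-1-yl)-4-[(1R,3Z)-1-hydroxy-6-[(4-methoxyphenyl)methoxy]-3-methylhex-3-en-1-yl]-3-methylideneoxolan-2-one
Product: 23 (4R,5R)-5-(2-bromoprop-2-en-1-yl)-4-[(1R)-1-hydroxy-2-[(2S,3R)-3-[2-[(4-methoxyphenyl)methoxy]ethyl]-2-methyloxiran-2-yl]ethyl]-3-methylideneoxolan-2-one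
Conditions: VO(acac)2 (cat.), t-BuOOH, CH2Cl2, 0 °C to rt
Reagents that add atoms: tert-butyl hydroperoxide, CC(C)(C)OO
Why: Vanadium-catalysed hydroxyl-directed epoxidation of the homoallylic alcohol. A chair-like vanadate transition state with C7 equatorial and the C1 terminus anti to C8 delivers oxygen to the face giving 10S,1R, and the Z olefin gives the cis-epoxide stereospecifically. The electron-poor methylene lactone and bromoalkene should not react.

Step 10
Reactants: 23 (4R,5R)-5-(2-bromoprop-2-en-1-yl)-4-[(1R)-1-hydroxy-2-[(2S,3R)-3-[2-[(4-methoxyphenyl)methoxy]ethyl]-2-methyloxiran-2-yl]ethyl]-3-methylideneoxolan-2-one; 24 (2R)-2-methylbutanoic acid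
Product: 25 (1R)-1-[(2R,3R)-2-(2-bromoprop-2-en-1-yl)-4-methylidene-5-oxooxolan-3-yl]-2-[(2S,3R)-3-[2-[(4-methoxyphenyl)methoxy]ethyl]-2-methyloxiran-2-yl]ethyl (2R)-2-methylbutanoate
Conditions: EDC·HCl, DMAP (cat.), CH2Cl2, 0 °C
Reagents that add atoms: none
Why: Steglich-type esterification of the secondary 8-hydroxyl with retention at C8; low temperature and catalytic DMAP should keep the α-centre of the acid intact.

Step 11
Reactants: 25 (1R)-1-[(2R,3R)-2-(2-bromoprop-2-en-1-yl)-4-methylidene-5-oxooxolan-3-yl]-2-[(2S,3R)-3-[2-[(4-methoxyphenyl)methoxy]ethyl]-2-methyloxiran-2-yl]ethyl (2R)-2-methylbutanoate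
Product: 26 (1R)-1-[(2R,3R)-2-(2-bromoprop-2-en-1-yl)-4-methylidene-5-oxooxolan-3-yl]-2-[(2S,3R)-3-(2-hydroxyethyl)-2-methyloxiran-2-yl]ethyl (2R)-2-methylbutanoate
Conditions: DDQ, CH2Cl2/pH 7 buffer, 0 °C
Reagents that add atoms: none
Why: Oxidative cleavage of the p-methoxybenzyl ether under neutral conditions, which the epoxide, esters and methylene lactone should tolerate.

Step 12
Reactants: 26 (1R)-1-[(2R,3R)-2-(2-bromoprop-2-en-1-yl)-4-methylidene-5-oxooxolan-3-yl]-2-[(2S,3R)-3-(2-hydroxyethyl)-2-methyloxiran-2-yl]ethyl (2R)-2-methylbutanoate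
Product: 27 (1R)-1-[(2R,3R)-2-(2-bromoprop-2-en-1-yl)-4-methylidene-5-oxooxolan-3-yl]-2-[(2S,3R)-2-methyl-3-(2-oxoethyl)oxiran-2-yl]ethyl (2R)-2-methylbutanoate
Conditions: Dess–Martin periodinane, NaHCO3, CH2Cl2, 0 °C; used crude
Reagents that add atoms: none
Why: Buffered Dess–Martin oxidation gives the C3 aldehyde without base, which matters because the aldehyde is β to the epoxide and would open it by E1cB.

Step 13
Reactants: 27 (1R)-1-[(2R,3R)-2-(2-bromoprop-2-en-1-yl)-4-methylidene-5-oxooxolan-3-yl]-2-[(2S,3R)-2-methyl-3-(2-oxoethyl)oxiran-2-yl]ethyl (2R)-2-methylbutanoate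
Product: 29 (1R,6R,7S,8R,10S)-1,10-epoxy-3-hydroxygermacra-4(15),11(13)-dien-6,12-olid-8-yl (2R)-2-methylbutanoate (both C3 epimers), via alkenylchromium 28 (not isolated)
Conditions: CrCl2 (10 equiv), NiCl2 (0.1 equiv), DMSO/THF, rt, 0.003 M, slow addition
Reagents that add atoms: none
Why: Nozaki–Hiyama–Kishi reaction: zerovalent nickel inserts into the C4–Br bond, transmetalation gives the alkenyl species of trivalent chromium, and this adds to the C3 aldehyde to close the ten-membered ring. The C3 configuration is irrelevant because C3 becomes the ketone.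

Step 14
Reactants: 29 (1R,6R,7S,8R,10S)-1,10-epoxy-3-hydroxygermacra-4(15),11(13)-dien-6,12-olid-8-yl (2R)-2-methylbutanoate (both C3 epimers)
Product: 30 (1R,6R,7R,8R,10S)-1,10:4,15-diepoxy-3-hydroxygermacr-11(13)-en-6,12-olid-8-yl (2R)-2-methylbutanoate (C3/C4 epimers)
Conditions: VO(acac)2 (cat.), t-BuOOH, CH2Cl2, 0 °C
Reagents that add atoms: tert-butyl hydroperoxide, CC(C)(C)OO
Why: Vanadium-catalysed directed epoxidation of the allylic alcohol oxidizes only the C4=C15 olefin; the conjugated C11=C13 olefin is electron-poor and should not react.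

Step 15
Reactants: 30 (1R,6R,7R,8R,10S)-1,10:4,15-diepoxy-3-hydroxygermacr-11(13)-en-6,12-olid-8-yl (2R)-2-methylbutanoate (C3/C4 epimers)
Product: 31 (1R,6R,7R,8R,10S)-1,10:4,15-diepoxy-3-oxogermacr-11(13)-en-6,12-olid-8-yl (2R)-2-methylbutanoate (C4 epimers)
Conditions: Dess–Martin periodinane, NaHCO3, CH2Cl2, 0 °C
Reagents that add atoms: none
Why: Base-free alcohol oxidation to the α,β-epoxy ketone; the C3 epimers converge here.

Step 16
Reactants: 31 (1R,6R,7R,8R,10S)-1,10:4,15-diepoxy-3-oxogermacr-11(13)-en-6,12-olid-8-yl (2R)-2-methylbutanoate (C4 epimers)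
Product: 33 (1R,4S,6R,7S,8R,10S)-1,10-epoxy-15-hydroxy-3-oxogermacr-11(13)-en-6,12-olid-8-yl (2R)-2-methylbutanoate (CNP0219035.1), via samarium enolate 32 (not isolated)
Conditions: SmI2 (2.2 equiv), THF/MeOH, −90 °C; pH 7 buffer
Reagents that add atoms: none
Why: Ketyl formation and cleavage of the Cα–O bond of the α,β-epoxy ketone (samarium diiodide reduction of epoxy ketones to β-hydroxy ketones) releases the C15 alkoxide and enolate 32, into which both C4 epimers converge. Protonation by methanol on the exposed face of the chelated enolate sets C4; the required 4S outcome cannot be predicted with confidence. At −90 °C the isolated epoxide, the esters and the methylene lactone should survive.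

## Compound list

1 | methyl furan-2-carboxylate | COC(=O)c1ccco1 | starting material
2 | ethyl diazoacetate | CCOC(=O)C=[N+]=[N-] | starting material
3 | 6-ethyl 3-methyl (1R,5R,6R)-2-oxabicyclo[3.1.0]hex-3-ene-3,6-dicarboxylate | COC(=O)C1=C[C@@H]2[C@@H](C(=O)OCC)[C@@H]2O1 | intermediate
4 | secondary ozonide (1,2,4-trioxolane) of 3 across the enol-ether double bond | CCOC(=O)[C@@H]1[C@H]2C3OOC(O3)(C(=O)OC)O[C@@H]12 | intermediate
5 | ethyl (1R,2R,3R)-2-formyl-3-[(2-methoxy-2-oxoacetyl)oxy]cyclopropane-1-carboxylate | CCOC(=O)[C@@H]1[C@@H](C=O)[C@H]1OC(=O)C(=O)OC | intermediate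
6 | (2-bromoprop-2-en-1-yl)trimethylsilane | C=C(Br)C[Si](C)(C)C | starting material
7 | ethyl (1R,2S,3R)-2-[(1R)-3-bromo-1-hydroxybut-3-en-1-yl]-3-[(2-methoxy-2-oxoacetyl)oxy]cyclopropane-1-carboxylate | CCOC(=O)[C@@H]1[C@@H]([C@H](O)CC(Br)=C)[C@H]1OC(=O)C(=O)OC | intermediate
8 | ethyl (1R,2S,3R)-2-[(1R)-3-bromo-1-hydroxybut-3-en-1-yl]-3-hydroxycyclopropane-1-carboxylate | CCOC(=O)[C@@H]1[C@@H]([C@H](O)CC(Br)=C)[C@H]1O | intermediate
9 | ethyl (3S,4R)-6-bromo-3-formyl-4-hydroxyhept-6-enoate | CCOC(=O)C[C@H](C=O)[C@H](O)CC(Br)=C | intermediate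
10 | (2R,3S)-2-(2-bromoprop-2-en-1-yl)-5-oxooxolane-3-carbaldehyde | O=C[C@H]1CC(=O)O[C@@H]1CC(Br)=C | intermediate
11 | 3-[(4-methoxyphenyl)methoxy]propan-1-ol | COc1ccc(COCCCO)cc1 | starting material
12 | N,N-di(propan-2-yl)carbamoyl chloride | CC(C)N(C(C)C)C(Cl)=O | starting material
13 | 3-[(4-methoxyphenyl)methoxy]propyl N,N-di(propan-2-yl)carbamate | COc1ccc(COCCCOC(=O)N(C(C)C)C(C)C)cc1 | intermediate
14 | 4,4,5,5-tetramethyl-2-(prop-1-en-2-yl)-1,3,2-dioxaborolane | C=C(C)B1OC(C)(C)C(C)(C)O1 | starting material
15 | (1S)-1-lithio-3-[(4-methoxyphenyl)methoxy]propyl N,N-di(propan-2-yl)carbamate (sparteine complex) | [Li][C@@H](CCOCc1ccc(OC)cc1)OC(=O)N(C(C)C)C(C)C | intermediate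
16 | lithium boronate complex of 15 with 14 (carbamate-bearing carbon S) | [Li+].C=C(C)[B-]1(OC(C)(C)C(C)(C)O1)[C@@H](CCOCc1ccc(OC)cc1)OC(=O)N(C(C)C)C(C)C | intermediate
17 | 2-[(3R)-5-[(4-methoxyphenyl)methoxy]-2-methylpent-1-en-3-yl]-4,4,5,5-tetramethyl-1,3,2-dioxaborolane | C=C(C)[C@@H](CCOCc1ccc(OC)cc1)B1OC(C)(C)C(C)(C)O1 | intermediate
18 | O8-(pinacolatoboryl) ester of 19 | C=C(Br)C[C@H]1OC(=O)C[C@@H]1[C@H](OB2OC(C)(C)C(C)(C)O2)C/C(C)=C\CCOCc3ccc(OC)cc3 | intermediate
19 | (4R,5R)-5-(2-bromoprop-2-en-1-yl)-4-[(1R,3Z)-1-hydroxy-6-[(4-methoxyphenyl)methoxy]-3-methylhex-3-en-1-yl]oxolan-2-one | C=C(Br)C[C@H]1OC(=O)C[C@@H]1[C@H](O)C/C(C)=C\CCOCc2ccc(OC)cc2 | intermediate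
20 | 3-[(dimethylamino)methyl] derivative of 19 (C11 epimers) | C=C(Br)C[C@H]1OC(=O)C(CN(C)C)[C@@H]1[C@H](O)C/C(C)=C\CCOCc2ccc(OC)cc2 | intermediate
21 | trimethylammonium iodide (methiodide) of 20 | C=C(Br)C[C@H]1OC(=O)C(C[N+](C)(C)C)[C@@H]1[C@H](O)C/C(C)=C\CCOCc2ccc(OC)cc2.[I-] | intermediate
22 | (4R,5R)-5-(2-bromoprop-2-en-1-yl)-4-[(1R,3Z)-1-hydroxy-6-[(4-methoxyphenyl)methoxy]-3-methylhex-3-en-1-yl]-3-methylideneoxolan-2-one | C=C(Br)C[C@H]1OC(=O)C(=C)[C@@H]1[C@H](O)C/C(C)=C\CCOCc2ccc(OC)cc2 | intermediate
23 | (4R,5R)-5-(2-bromoprop-2-en-1-yl)-4-[(1R)-1-hydroxy-2-[(2S,3R)-3-[2-[(4-methoxyphenyl)methoxy]ethyl]-2-methyloxiran-2-yl]ethyl]-3-methylideneoxolan-2-one | C=C(Br)C[C@H]1OC(=O)C(=C)[C@@H]1[C@H](O)C[C@]2(C)O[C@@H]2CCOCc3ccc(OC)cc3 | intermediate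
24 | (2R)-2-methylbutanoic acid | CC[C@@H](C)C(=O)O | starting material
25 | (1R)-1-[(2R,3R)-2-(2-bromoprop-2-en-1-yl)-4-methylidene-5-oxooxolan-3-yl]-2-[(2S,3R)-3-[2-[(4-methoxyphenyl)methoxy]ethyl]-2-methyloxiran-2-yl]ethyl (2R)-2-methylbutanoate | C=C(Br)C[C@H]1OC(=O)C(=C)[C@@H]1[C@H](OC(=O)[C@H](C)CC)C[C@]2(C)O[C@@H]2CCOCc3ccc(OC)cc3 | intermediate
26 | (1R)-1-[(2R,3R)-2-(2-bromoprop-2-en-1-yl)-4-methylidene-5-oxooxolan-3-yl]-2-[(2S,3R)-3-(2-hydroxyethyl)-2-methyloxiran-2-yl]ethyl (2R)-2-methylbutanoate | C=C(Br)C[C@H]1OC(=O)C(=C)[C@@H]1[C@H](OC(=O)[C@H](C)CC)C[C@]2(C)O[C@@H]2CCO | intermediate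
27 | (1R)-1-[(2R,3R)-2-(2-bromoprop-2-en-1-yl)-4-methylidene-5-oxooxolan-3-yl]-2-[(2S,3R)-2-methyl-3-(2-oxoethyl)oxiran-2-yl]ethyl (2R)-2-methylbutanoate | C=C(Br)C[C@H]1OC(=O)C(=C)[C@@H]1[C@H](OC(=O)[C@H](C)CC)C[C@]2(C)O[C@@H]2CC=O | intermediate
28 | alkenylchromium dichloride formed from 27 at C4 | C=C(C[C@H]1OC(=O)C(=C)[C@@H]1[C@H](OC(=O)[C@H](C)CC)C[C@]2(C)O[C@@H]2CC=O)[Cr](Cl)Cl | intermediate
29 | (1R,6R,7S,8R,10S)-1,10-epoxy-3-hydroxygermacra-4(15),11(13)-dien-6,12-olid-8-yl (2R)-2-methylbutanoate, both C3 epimers | C=C1C(=O)O[C@@H]2CC(=C)C(O)C[C@H]3O[C@@]3(C)C[C@@H](OC(=O)[C@H](C)CC)[C@@H]12 | intermediate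
30 | (1R,6R,7R,8R,10S)-1,10:4,15-diepoxy-3-hydroxygermacr-11(13)-en-6,12-olid-8-yl (2R)-2-methylbutanoate, epimers at C3 and C4 | C=C1C(=O)O[C@@H]2CC3(CO3)C(O)C[C@H]4O[C@@]4(C)C[C@@H](OC(=O)[C@H](C)CC)[C@@H]12 | intermediate
31 | (1R,6R,7R,8R,10S)-1,10:4,15-diepoxy-3-oxogermacr-11(13)-en-6,12-olid-8-yl (2R)-2-methylbutanoate, C4 epimers | C=C1C(=O)O[C@@H]2CC3(CO3)C(=O)C[C@H]4O[C@@]4(C)C[C@@H](OC(=O)[C@H](C)CC)[C@@H]12 | intermediate
32 | bis(diiodosamarium) enolate/alkoxide (C3=C4 enolate, C15 alkoxide) | C=C1C(=O)O[C@@H]2CC(CO[Sm](I)I)=C(O[Sm](I)I)C[C@H]3O[C@@]3(C)C[C@@H](OC(=O)[C@H](C)CC)[C@@H]12 | intermediate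
33 | (1R,4S,6R,7S,8R,10S)-1,10-epoxy-15-hydroxy-3-oxogermacr-11(13)-en-6,12-olid-8-yl (2R)-2-methylbutanoate (CNP0219035.1) | C=C1C(=O)O[C@@H]2C[C@@H](CO)C(=O)C[C@H]3O[C@@]3(C)C[C@@H](OC(=O)[C@H](C)CC)[C@@H]12 | target

## Step count and risks

Total: 16 steps. Longest linear sequence: 14 steps (steps 1–4 and 7–16); steps 5–6 form the two-step side branch.

**Step 7 (key step).** The likely failure is double diastereodifferentiation. The Felkin–Anh preference of aldehyde 10 is expected to oppose the reagent. The union may then become slow, and part of the material may pass through the chair with an equatorial C2 chain, losing Z geometry and C8 control together. A slow reaction also exposes 10 to base- or Lewis-acid-induced lactone opening. The fallback sets out from 10 and 11 and returns at 19; it separates carbinol and olefin construction. A reagent-controlled aldol addition of the diisopinocampheylboron enolate of acetone to 10 gives β-hydroxy methyl ketone F1, which is silylated (Et3SiCl, imidazole) to triethylsilyl ether F2. Alcohol 11 is converted (PPh3, iodine, imidazole) into iodide F3 and then (PPh3, MeCN, reflux) into phosphonium iodide F4. The unstabilized ylide from F4 (NaHMDS, THF, −78 °C) olefinates the methyl ketone of F2 in a Z-selective Wittig reaction, placing the ylide substituent cis to the larger ketone substituent, to give silyl ether F5. HF·pyridine then returns 19.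

**Step 13 (ring closure).** The likely failures are slow closure of the strained ten-membered ring, so that intermolecular coupling or protodehalogenation competes, and chloride opening of the trisubstituted epoxide by Lewis acidic trivalent chromium. The fallback sets out from 27 and returns at 29; it changes the organometallic manifold from a stoichiometric reductive one to a redox-neutral catalytic one. Miyaura borylation (B2pin2, Pd(dppf)Cl2, KOAc, dioxane) converts the bromoalkene into alkenyl pinacol boronate F6. A rhodium-catalysed intramolecular 1,2-addition of the alkenylboronate to the aldehyde ([Rh(OH)(cod)]2, dioxane/H2O, high dilution) then forms the same C3–C4 bond without chromium.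

**Step 16 (final reduction).** The likely failures are poor facial selectivity in the protonation of enolate 32, giving the wrong C4 configuration, competing reduction of the methylene lactone, and dehydration of the product. The fallback sets out from 29 and returns at 33; it replaces substrate-controlled enolate protonation with a catalyst-controlled conjugate addition. Dess–Martin oxidation of 29 gives cross-conjugated enone F7. Copper-catalysed conjugate borylation (B2pin2, CuCl, a chiral bisphosphine, MeOH) gives β-boryl ketone F8, with C4 set by ligand-controlled protonation of the copper enolate. Oxidation of the C–B bond (NaBO3·4H2O, THF/H2O) gives 33. The open question in this fallback is chemoselectivity between the enone and the methylene lactone.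

**Step 9 (directed epoxidation).** The likely failure is insufficient facial selectivity in the open chain, through a competing vanadate chair that places the C10 methyl equatorial. The fallback sets out from 22 and returns at 25; it replaces substrate direction with reagent control. 22 is first esterified with 24 (as in step 10) to give ester F9. F9 is then epoxidized with a chiral dioxirane (Shi epoxidation, using a ketone catalyst suited to cis-trisubstituted olefins, Oxone, buffered MeCN/H2O), which gives 25 directly.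

## Further compounds

F1 | step 7 | (4R,5R)-5-(2-bromoprop-2-en-1-yl)-4-[(1R)-1-hydroxy-3-oxobutyl]oxolan-2-one | C=C(Br)C[C@H]1OC(=O)C[C@@H]1[C@H](O)CC(C)=O
F2 | step 7 | (4S,5R)-5-(2-bromoprop-2-en-1-yl)-4-[(1R)-3-oxo-1-[(triethylsilyl)oxy]butyl]oxolan-2-one | C=C(Br)C[C@H]1OC(=O)C[C@@H]1[C@H](O[Si](CC)(CC)CC)CC(C)=O
F3 | step 7 | 1-[(3-iodopropoxy)methyl]-4-methoxybenzene | COc1ccc(COCCCI)cc1
F4 | step 7 | {3-[(4-methoxyphenyl)methoxy]propyl}triphenylphosphonium iodide | COc1ccc(COCCC[P+](c2ccccc2)(c2ccccc2)c2ccccc2)cc1.[I-]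
F5 | step 7 | O8-triethylsilyl ether of 19 | C=C(Br)C[C@H]1OC(=O)C[C@@H]1[C@H](O[Si](CC)(CC)CC)C/C(C)=C\CCOCc2ccc(OC)cc2
F6 | step 13 | analogue of 27 with a 4,4,5,5-tetramethyl-1,3,2-dioxaborolan-2-yl group in place of bromine at C4 | C=C(C[C@H]1OC(=O)C(=C)[C@@H]1[C@H](OC(=O)[C@H](C)CC)C[C@]2(C)O[C@@H]2CC=O)B3OC(C)(C)C(C)(C)O3
F7 | step 16 | (1R,6R,7S,8R,10S)-1,10-epoxy-3-oxogermacra-4(15),11(13)-dien-6,12-olid-8-yl (2R)-2-methylbutanoate | C=C1C(=O)O[C@@H]2CC(=C)C(=O)C[C@H]3O[C@@]3(C)C[C@@H](OC(=O)[C@H](C)CC)[C@@H]12
F8 | step 16 | (1R,4R,6R,7S,8R,10S)-1,10-epoxy-3-oxo-15-(4,4,5,5-tetramethyl-1,3,2-dioxaborolan-2-yl)germacr-11(13)-en-6,12-olid-8-yl (2R)-2-methylbutanoate | C=C1C(=O)O[C@@H]2C[C@@H](CB3OC(C)(C)C(C)(C)O3)C(=O)C[C@H]4O[C@@]4(C)C[C@@H](OC(=O)[C@H](C)CC)[C@@H]12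
F9 | step 9 | (1R,3Z)-1-[(2R,3R)-2-(2-bromoprop-2-en-1-yl)-4-methylidene-5-oxooxolan-3-yl]-6-[(4-methoxyphenyl)methoxy]-3-methylhex-3-en-1-yl (2R)-2-methylbutanoate | C=C(Br)C[C@H]1OC(=O)C(=C)[C@@H]1[C@H](OC(=O)[C@H](C)CC)C/C(C)=C\CCOCc2ccc(OC)cc2
A1 | alternative 1 | methyl (2Z,4R,6Z,9R,10S)-2-(bromomethyl)-4,9-bis[(tert-butyldimethylsilyl)oxy]-10-{[(4-methoxyphenyl)methoxy]methyl}-6-methyl-12-oxododeca-2,6-dienoate (seco aldehyde, C3 carbinol configuration arbitrary) | O=CC[C@@H](COCc1ccc(OC)cc1)[C@H](O[Si](C)(C)C(C)(C)C)C/C=C(C)\C[C@@H](O[Si](C)(C)C(C)(C)C)/C=C(CBr)/C(=O)OC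
A2 | alternative 2 | trans-lactone diene: (1R)-1-[(2R,3S)-2-[(2S)-3-[(tert-butyldimethylsilyl)oxy]-2-{[(4-methoxyphenyl)methoxy]methyl}hex-5-en-1-yl]-4-methylidene-5-oxooxolan-3-yl]-3-methylbut-3-en-1-yl (2R)-2-methylbutanoate (C3 configuration arbitrary) | C=C1C(=O)O[C@H](C[C@@H](COCc2ccc(OC)cc2)[C@H](O[Si](C)(C)C(C)(C)C)CC=C)[C@H]1[C@H](OC(=O)[C@H](C)CC)CC(C)=C
A3 | alternative 3 | trans-6-[(E)-2-[(tert-butyldimethylsilyl)oxy]ethenyl]-1-{3-[(4-methoxyphenyl)methoxy]prop-1-en-2-yl}-4-methylcyclohex-3-en-1-ol | C=C(COCc1ccc(OC)cc1)[C@@]1(O)CC=C(C)C[C@@H]1/C=C/O[Si](C)(C)C(C)(C)C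
A4 | alternative 3 | (3Z,7E)-9-[(tert-butyldimethylsilyl)oxy]-2-{[(4-methoxyphenyl)methoxy]methyl}... cyclodeca-3,7-dienone ring-expansion product: (Z)-C1=C10, (E)-C7=C8, 6-silyloxy, 4-(PMB-oxymethyl), 3-oxo (germacrane locants; C4 and C6 unassigned) | O=C1C/C=C(C)\C/C=C/C(O[Si](C)(C)C(C)(C)C)CC1COCc1ccc(OC)cc1
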